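**Plan**
The target is an achiral p-terphenyl. Central ring B carries benzoates on C1 and C2, the 4-hydroxyphenyl rings A and C on C3 and C6, and free hydroxyls on C4 and C5.
Retrosynthetic cuts, in order: the two benzyl groups placed on the outer phenol oxygens, then the C1–O and C2–O bonds to the benzoates, then the C3–ring A and C6–ring C biaryl bonds.
Enabling feature: oxidising the C4/C5 catechol gives an o-quinone whose two beta (acceptor) carbons are C1 and C2. Its alpha carbons C3 and C6 are fully substituted by rings A and C, so an external nucleophile can only end up on C1 and C2.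
Forward order: no ring is built. Ring B (1, masked as 2) is joined to rings A and C (both from 3) in one twofold Suzuki–Miyaura coupling (4). The catechol is freed (5), both benzoates are introduced from 6 at the anode (through 7, 8, 9 to 10), and the benzyl groups are removed (11).
Stereochemistry: there is no stereocentre and no stereogenic axis (rings A and C are symmetric about their axes), so nothing has to be controlled.

Key step: step 4

Assumption: 3,6-dibromocatechol 1 is treated as a catalogue compound, and the anode potential of step 4 is left to be fixed by cyclic voltammetry in the actual buffer.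

**Step 1**
Reactants: 1 3,6-dibromobenzene-1,2-diol
Product: 2 1,4-dibromo-2,3-bis(methoxymethoxy)benzene
Conditions: MOMCl (3 equiv), K2CO3 (4 equiv), DMF, argon, 0 °C to rt
Reagents that add atoms: chloromethyl methyl ether (MOMCl), COCCl
Why: Williamson-type O-alkylation (MOM ether formation) of two acidic, bromine-flanked phenols by a very reactive alpha-chloro ether masks the catechol, which would otherwise chelate palladium and esterify the boronic acid in step 2.

**Step 2**
Reactants: 2 1,4-dibromo-2,3-bis(methoxymethoxy)benzene; 3 4-benzyloxyphenylboronic acid (2.5 equiv)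
Product: 4 4,4''-bis(benzyloxy)-2',3'-bis(methoxymethoxy)-1,1':4',1''-terphenyl
Conditions: Pd(OAc)2 (5 mol%), SPhos (10 mol%), K3PO4 (4 equiv), toluene/H2O, argon, 90 °C
Reagents that add atoms: none
Why: In this twofold Suzuki–Miyaura coupling, zerovalent palladium carrying the bulky, electron-rich SPhos ligand should insert into both ortho-alkoxy C–Br bonds, and MOM and benzyl ethers are inert to aqueous phosphate.

**Step 3**
Reactants: 4 4,4''-bis(benzyloxy)-2',3'-bis(methoxymethoxy)-1,1':4',1''-terphenyl
Product: 5 3,6-bis(4-benzyloxyphenyl)benzene-1,2-diol
Conditions: conc. HCl (cat.), MeOH/THF, argon, 50 °C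
Reagents that add atoms: none
Why: Acid-catalysed acetal exchange (standard MOM cleavage) passes the formaldehyde unit to methanol and frees both phenols, while benzyl aryl ethers are stable to dilute acid at this temperature.

**Step 4**
Reactants: 5 3,6-bis(4-benzyloxyphenyl)benzene-1,2-diol; 6 benzoic acid
Product: 10 4,4''-bis(benzyloxy)-5',6'-dihydroxy-1,1':4',1''-terphenyl-2',3'-diyl dibenzoate, via o-quinone 7 (not isolated), via monobenzoate catechol 8 (not isolated), via monobenzoate o-quinone 9 (not isolated)
Conditions: controlled-potential electrolysis, divided H-cell (glass frit), reticulated vitreous carbon anode, Pt cathode; anolyte 5, Bu4N(O2CPh) (10 equiv), 6 (3 equiv), Bu4NPF6, dry MeCN/CH2Cl2, 3 Å sieves; catholyte 6, Bu4NPF6, MeCN; argon, 25 °C; anode held about 0.1 volt positive of the oxidation wave of 8 (read from voltammograms taken during the run), 4 F/mol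
Reagents that add atoms: tetrabutylammonium benzoate, CCCC[N+](CCCC)(CCCC)CCCC.[O-]C(=O)c1ccccc1 (carrier form of the benzoate; it exchanges protons with 6, which is the net benzoate source)
Why: Proposed new method: at the carbon anode 5 loses two electrons and two protons (taken up by benzoate) to give o-quinone 7, benzoate adds to the beta carbon C1 of the O=C5–C6=C1 enone, and proton transfer through the buffer rearomatises the adduct to catechol 8; the same oxidation–addition–tautomerisation cycle through 9 places the second benzoate on C2, the terminus of the O=C4–C3=C2 enone, while the protons are discharged as hydrogen at the cathode. The closest known reaction types are the anodic oxidation of catechols in the presence of methanol, sulfinates or amines, the conversion of 3,6-dialkyl-o-quinones into their 4,5-dimethoxy derivatives, the intramolecular carboxylate capture that turns oxidised 3-(3,4-dihydroxyphenyl)propanoic acids into dihydroxydihydrocoumarins, and the Thiele–Winter acetoxylation; what has not been shown is intermolecular capture by a free carboxylate, twice, on a 3,6-diaryl substrate. No ring closes and no stereocentre forms. Site selectivity rests on rings A and C, which occupy the alpha carbons C3 and C6 and leave only C1 and C2 able to rearomatise after attack, and attack of benzoate at the already substituted C1 of 9 merely exchanges one benzoate for another. Chemoselectivity rests on the order of oxidation potentials: a catechol with a carboxylate base at hand is oxidised well below the benzyloxyphenyl rings and below the Kolbe discharge of benzoate, each acyloxy group makes the next catechol harder to oxidise so that 10 lags behind 5 and 8, and the quinone of 10 would have no open carbon in any case. The weak nucleophile is helped by the dry aprotic medium, the non-coordinating tetrabutylammonium cation and an excess of benzoate over acid (an equimolar mixture is largely locked up as the hydrogen-bonded acid–benzoate pair), the sieves remove water as a competitor, the divided cell lets 7 and 9 live long enough to be captured, and the meta relation between each ester oxygen and the nearest hydroxyl rules out acyl migration in 8 and 10.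

**Step 5**
Reactants: 10 4,4''-bis(benzyloxy)-5',6'-dihydroxy-1,1':4',1''-terphenyl-2',3'-diyl dibenzoate
Product: 11 4,4'',5',6'-tetrahydroxy-1,1':4',1''-terphenyl-2',3'-diyl dibenzoate (target)
Conditions: H2 (1 atm), 10% Pd/C, EtOAc/THF, rt; filtration and concentration under argon
Reagents that add atoms: none
Why: Catalytic hydrogenolysis cleaves the two benzylic C–O bonds under conditions that leave aryl benzoates, phenols and arene rings untouched, and the aprotic solvent avoids ester solvolysis.

**Compound list**
1 | 3,6-dibromobenzene-1,2-diol | Oc1c(Br)ccc(Br)c1O | starting material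
2 | 1,4-dibromo-2,3-bis(methoxymethoxy)benzene | COCOc1c(Br)ccc(Br)c1OCOC | intermediate
3 | 4-benzyloxyphenylboronic acid | OB(O)c1ccc(OCc2ccccc2)cc1 | starting material
4 | 4,4''-bis(benzyloxy)-2',3'-bis(methoxymethoxy)-1,1':4',1''-terphenyl | COCOc1c(-c2ccc(OCc3ccccc3)cc2)ccc(-c2ccc(OCc3ccccc3)cc2)c1OCOC | intermediate
5 | 3,6-bis(4-benzyloxyphenyl)benzene-1,2-diol | Oc1c(O)c(-c2ccc(OCc3ccccc3)cc2)ccc1-c1ccc(OCc2ccccc2)cc1 | intermediate
6 | benzoic acid | O=C(O)c1ccccc1 | starting material
7 | 3,6-bis(4-benzyloxyphenyl)cyclohexa-3,5-diene-1,2-dione (o-quinone) | O=C1C(=O)C(-c2ccc(OCc3ccccc3)cc2)=CC=C1-c1ccc(OCc2ccccc2)cc1 | intermediate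
8 | 2,5-bis(4-benzyloxyphenyl)-3,4-dihydroxyphenyl benzoate (monobenzoate catechol) | Oc1c(O)c(-c2ccc(OCc3ccccc3)cc2)c(OC(=O)c2ccccc2)cc1-c1ccc(OCc2ccccc2)cc1 | intermediate
9 | 2,5-bis(4-benzyloxyphenyl)-3,4-dioxocyclohexa-1,5-dien-1-yl benzoate (monobenzoate o-quinone) | O=C1C(=O)C(-c2ccc(OCc3ccccc3)cc2)=C(OC(=O)c2ccccc2)C=C1-c1ccc(OCc2ccccc2)cc1 | intermediate
10 | 4,4''-bis(benzyloxy)-5',6'-dihydroxy-1,1':4',1''-terphenyl-2',3'-diyl dibenzoate | O=C(Oc1c(OC(=O)c2ccccc2)c(-c2ccc(OCc3ccccc3)cc2)c(O)c(O)c1-c1ccc(OCc2ccccc2)cc1)c1ccccc1 | intermediate
11 | 4,4'',5',6'-tetrahydroxy-1,1':4',1''-terphenyl-2',3'-diyl dibenzoate | O=C(Oc1c(OC(=O)c2ccccc2)c(-c2ccc(O)cc2)c(O)c(O)c1-c1ccc(O)cc1)c1ccccc1 | target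

**Step count**
Total steps: 5. Longest linear sequence: 5 (1 → 2 → 4 → 5 → 10 → 11).

**Steps most likely to fail**

1. **Step 4.**
   - Risk: capture of the quinones by benzoate may be slower than their loss. Loss could occur through reaction with traces of water, through coupling with unoxidised catechol, or through closure of a quinone oxygen onto the neighbouring benzyloxyphenyl ring. The second, more crowded addition may also stall after the first cycle.
   - Basis of the fallback (known chemistry only): ring B keeps the same substitution pattern when the C1/C2 and C4/C5 oxygen pairs are exchanged. The esters can therefore go on the two oxygens that 5 already owns. The two new oxygens can be brought in with methanol, the nucleophile for which twofold addition to electrogenerated o-quinones is established.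
   - Route: setting out from 5, a six-electron anodic oxidation in MeOH/CH2Cl2 with NaOAc at a carbon anode should give 3,6-bis(4-benzyloxyphenyl)-4,5-dimethoxy-o-benzoquinone F1. Aqueous Na2S2O4 should reduce it to 3,6-bis(4-benzyloxyphenyl)-4,5-dimethoxybenzene-1,2-diol F2. Benzoyl chloride, pyridine and DMAP in CH2Cl2 should acylate both hydroxyls to give 3,6-bis(4-benzyloxyphenyl)-4,5-dimethoxy-1,2-phenylene dibenzoate F3. BBr3 in CH2Cl2 (−78 to 0 °C) should then cleave the two methyl and the two benzyl ethers in one operation. The aryl benzoates offer no alkyl–oxygen bond to this reagent, and the route comes back at 11.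

2. **Step 2.**
   - Risk: after the first coupling the remaining C–Br bond sits on a more electron-rich and more crowded ring, so the second oxidative addition may lag. Meanwhile the electron-rich boronic acid is consumed by protodeboronation and the bromide by hydrodehalogenation.
   - Fallback: reverse the roles of the partners. Setting out from 2, Miyaura borylation (B2pin2, Pd(dppf)Cl2, KOAc, dioxane, 90 °C) should give 2,2'-[2,3-bis(methoxymethoxy)-1,4-phenylene]bis(4,4,5,5-tetramethyl-1,3,2-dioxaborolane) F4. This is coupled with purchased 1-benzyloxy-4-iodobenzene (Ic1ccc(OCc2ccccc2)cc1) using Pd(PPh3)4 and K2CO3 in dioxane/H2O at 80 °C. Oxidative addition then takes place at an unhindered aryl iodide, and the route comes back at 4.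

3. **Step 5.**
   - Risk: the free catechol may foul the catalyst surface and slow the second debenzylation. Long exposure invites ester solvolysis, or air oxidation of the electron-rich ring B during filtration.
   - Fallback: a non-reductive Lewis-acid dealkylation in place of a surface-catalysed reduction. Setting out from 10, BCl3 with pentamethylbenzene as benzyl cation scavenger in CH2Cl2 at −78 °C, quenched with MeOH, should remove both benzyl groups in a homogeneous, oxygen-free medium that tolerates aryl esters. The route comes back at 11, and no new compound arises on this way (F0).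

**Further compounds**
F1 | step 4 | 3,6-bis(4-benzyloxyphenyl)-4,5-dimethoxycyclohexa-3,5-diene-1,2-dione | O=C1C(=O)C(-c2ccc(OCc3ccccc3)cc2)=C(OC)C(OC)=C1-c1ccc(OCc2ccccc2)cc1
F2 | step 4 | 3,6-bis(4-benzyloxyphenyl)-4,5-dimethoxybenzene-1,2-diol | COc1c(OC)c(-c2ccc(OCc3ccccc3)cc2)c(O)c(O)c1-c1ccc(OCc2ccccc2)cc1
F3 | step 4 | 3,6-bis(4-benzyloxyphenyl)-4,5-dimethoxy-1,2-phenylene dibenzoate | COc1c(OC)c(-c2ccc(OCc3ccccc3)cc2)c(OC(=O)c2ccccc2)c(OC(=O)c2ccccc2)c1-c1ccc(OCc2ccccc2)cc1
F4 | step 2 | 2,2'-[2,3-bis(methoxymethoxy)-1,4-phenylene]bis(4,4,5,5-tetramethyl-1,3,2-dioxaborolane) | COCOc1c(B2OC(C)(C)C(C)(C)O2)ccc(B2OC(C)(C)C(C)(C)O2)c1OCOC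
F0 | step 5 | none | none
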